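**Retrosynthetic overview**

1. Cembrane numbering is used: C1 is the ring CH bearing C15 (the oxygenated CMe2 carbon), then C2, C3=C4(Me), C5, C6, C7, C8(Me), C9, C10, C11=C12(Me), C13, C14. The strategy rests on the oxygens on C8 (oxirane carbon) and C10 (acetoxy carbinol), which lie on either side of the C9 methylene of the 14-membered carbocycle. This C8–C9–C10 unit is a masked β-hydroxy ketone, hence an isoxazoline, and the oxirane oxygen on C7 is allylic to the C8=C9 alkene from which that isoxazoline is made.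
2. Endgame disconnections: both acetates; oxirane C7–O (C8 alkoxide displacing a C7 mesylate with inversion); C10 carbinol (syn-1,3-reduction of a β-hydroxy enone); C8–OH and C10=O (N–O cleavage of an isoxazoline bridging C8 and C10).
3. Key disconnection: C9–C10 and O–C8 together, by intramolecular nitrile oxide cycloaddition of an acyclic enal oxime onto its own C8=C9 isopropenyl group, directed by the C7 magnesium alkoxide.
4. Acyclic precursor: C7 carbinol by CBS reduction of an isopropenyl ketone; C4–C5 by Negishi coupling of a Z-alkenyl iodide (C3=C4 from iodo-olefination of the C3 aldehyde); C11=C12 by Horner–Wadsworth–Emmons reaction of the C12 methyl ketone. Aldehyde, ketone and the C1 stereocentre come from ozonolysis of silylated (R)-α-terpineol.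
5. Ring order: the 14-membered carbocycle and the isoxazoline close together (step 12), the isoxazoline is opened (step 14), the oxirane closes last (step 16).

Key step: step 12

Remark: the oxime and the hydroximoyl chloride are written as single C=N isomers although either isomer leads to the same nitrile oxide, and (R)-α-terpineol is assumed to be of high enantiomeric purity because it is the only source of the C1 configuration, to which C7 is added by catalyst control and C8 and C10 by relay.

**Route**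

Step 1
Reactants: 1 (R)-α-terpineol
Product: 2 triethyl({2-[(1R)-4-methylcyclohex-3-en-1-yl]propan-2-yl}oxy)silane
Conditions: TESOTf, 2,6-lutidine, CH2Cl2, 0 °C
Reagents that add atoms: triethylsilyl trifluoromethanesulfonate, CC[Si](CC)(CC)OS(=O)(=O)C(F)(F)F
Why: Silylation with a silyl triflate and a hindered pyridine base protects the tertiary alcohol without touching the alkene, and the triethylsilyl ether is chosen to last until fluoride removal in step 17.

Step 2
Reactants: 2 triethyl({2-[(1R)-4-methylcyclohex-3-en-1-yl]propan-2-yl}oxy)silane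
Product: 3 (3R)-6-oxo-3-{2-[(triethylsilyl)oxy]propan-2-yl}heptanal
Conditions: O3, CH2Cl2, −78 °C; then PPh3, −78 °C to rt
Reagents that add atoms: ozone, [O-][O+]=O
Why: Ozonolysis with reductive work-up cleaves the only C=C bond into the C12 methyl ketone and the C3 aldehyde, and the C1 stereocentre is not α to either carbonyl and so cannot epimerize.

Step 3
Reactants: 3 (3R)-6-oxo-3-{2-[(triethylsilyl)oxy]propan-2-yl}heptanal; 4 ethyltriphenylphosphonium iodide
Product: 8 (5R,7Z)-8-iodo-5-{2-[(triethylsilyl)oxy]propan-2-yl}non-7-en-2-one, via ethylidenetriphenylphosphorane 5 (not isolated), via (1-iodoethyl)triphenylphosphonium iodide 6 (not isolated), via (1-iodoethylidene)triphenylphosphorane 7 (not isolated)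
Conditions: 4, n-BuLi, THF, 0 °C; I2, −78 °C; NaN(SiMe3)2, −20 °C; then 3, −78 °C
Reagents that add atoms: iodine, II
Why: In this Stork–Zhao-type Wittig iodo-olefination the α-iodo ylide 7 reacts at −78 °C only with the aldehyde, the methyl ketone being far less electrophilic, and kinetic formation of the cis-oxaphosphetane should place iodine cis to the chain, which fixes the Z geometry of C3=C4.

Step 4
Reactants: 8 (5R,7Z)-8-iodo-5-{2-[(triethylsilyl)oxy]propan-2-yl}non-7-en-2-one; 9 tert-butyl 2-(diethoxyphosphoryl)acetate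
Product: 10 tert-butyl (2E,6R,8Z)-9-iodo-3-methyl-6-{2-[(triethylsilyl)oxy]propan-2-yl}deca-2,8-dienoate
Conditions: NaH, THF, 0 °C to 50 °C; chromatographic removal of the minor 2Z isomer
Reagents that add atoms: none
Why: Horner–Wadsworth–Emmons olefination of the methyl ketone should place the ester trans to the longer chain (the E geometry of C11=C12) while the alkenyl iodide and silyl ether are inert to the phosphonate anion, and the tert-butyl ester is chosen so that it stays untouched in steps 6 and 7.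

Step 5
Reactants: 10 tert-butyl (2E,6R,8Z)-9-iodo-3-methyl-6-{2-[(triethylsilyl)oxy]propan-2-yl}deca-2,8-dienoate; 11 (3-ethoxy-3-oxopropyl)zinc bromide
Product: 12 1-tert-butyl 12-ethyl (2E,6R,8Z)-3,9-dimethyl-6-{2-[(triethylsilyl)oxy]propan-2-yl}dodeca-2,8-dienedioate
Conditions: Pd(PPh3)4 (cat.), THF, rt to 45 °C
Reagents that add atoms: none
Why: Negishi coupling of the alkenyl iodide with the zinc homoenolate under zerovalent palladium catalysis goes with retention of alkene geometry and tolerates both esters, so the C4–C5 bond is made and C3=C4 keeps the Z geometry set in step 3.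

Step 6
Reactants: 12 1-tert-butyl 12-ethyl (2E,6R,8Z)-3,9-dimethyl-6-{2-[(triethylsilyl)oxy]propan-2-yl}dodeca-2,8-dienedioate
Product: 13 tert-butyl (2E,6R,8Z)-12-[methoxy(methyl)amino]-3,9-dimethyl-12-oxo-6-{2-[(triethylsilyl)oxy]propan-2-yl}dodeca-2,8-dienoate
Conditions: MeNHOMe·HCl, i-PrMgCl, THF, −20 °C
Reagents that add atoms: N,O-dimethylhydroxylamine hydrochloride, CNOC.Cl
Why: The chloromagnesium amide formed from the amine salt and i-PrMgCl converts the unhindered saturated ethyl ester into the Weinreb amide (ester aminolysis), whereas the conjugated, hindered tert-butyl ester does not react at this temperature.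

Step 7
Reactants: 13 tert-butyl (2E,6R,8Z)-12-[methoxy(methyl)amino]-3,9-dimethyl-12-oxo-6-{2-[(triethylsilyl)oxy]propan-2-yl}dodeca-2,8-dienoate; 14 isopropenylmagnesium bromide
Product: 15 tert-butyl (2E,6R,8Z)-3,9,13-trimethyl-12-oxo-6-{2-[(triethylsilyl)oxy]propan-2-yl}tetradeca-2,8,13-trienoate
Conditions: THF, −78 °C to 0 °C; inverse quench into cold aq. NH4Cl
Reagents that add atoms: none
Why: Grignard addition to the Weinreb amide stops at the chelated tetrahedral intermediate and releases the isopropenyl ketone (C7 carbonyl, C8=C9) only on quench, and the β,β-disubstituted tert-butyl enoate is too unreactive to compete.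

Step 8
Reactants: 15 tert-butyl (2E,6R,8Z)-3,9,13-trimethyl-12-oxo-6-{2-[(triethylsilyl)oxy]propan-2-yl}tetradeca-2,8,13-trienoate
Product: 16 tert-butyl (2E,6R,8Z,12R)-12-hydroxy-3,9,13-trimethyl-6-{2-[(triethylsilyl)oxy]propan-2-yl}tetradeca-2,8,13-trienoate
Conditions: (S)-2-methyl-CBS-oxazaborolidine (cat.), catecholborane, toluene, −78 °C
Reagents that add atoms: none
Why: In this Corey–Bakshi–Shibata reduction the isopropenyl group acts as the large and the C6 methylene chain as the small ketone substituent, so the (S)-catalyst should give the 12R carbinol (C7 of the skeleton, R), and catecholborane at −78 °C leaves the alkenes and the enoate alone.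

Step 9
Reactants: 16 tert-butyl (2E,6R,8Z,12R)-12-hydroxy-3,9,13-trimethyl-6-{2-[(triethylsilyl)oxy]propan-2-yl}tetradeca-2,8,13-trienoate
Product: 17 (2E,6R,8Z,12R)-3,9,13-trimethyl-6-{2-[(triethylsilyl)oxy]propan-2-yl}tetradeca-2,8,13-triene-1,12-diol
Conditions: i-Bu2AlH (excess), CH2Cl2, −78 °C to 0 °C; aq. KNaC4H4O6
Reagents that add atoms: none
Why: i-Bu2AlH reduces the conjugated tert-butyl ester in a 1,2 sense to the primary allylic alcohol (ester reduction) after the free hydroxyl has become its aluminium alkoxide, and no stereocentre or alkene geometry is affected.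

Step 10
Reactants: 17 (2E,6R,8Z,12R)-3,9,13-trimethyl-6-{2-[(triethylsilyl)oxy]propan-2-yl}tetradeca-2,8,13-triene-1,12-diol
Product: 18 (2E,6R,8Z,12R)-12-hydroxy-3,9,13-trimethyl-6-{2-[(triethylsilyl)oxy]propan-2-yl}tetradeca-2,8,13-trienal
Conditions: TEMPO (cat.), PhI(OAc)2, CH2Cl2, rt
Reagents that add atoms: none
Why: The oxoammonium oxidation with TEMPO and PhI(OAc)2 is selective for primary over secondary alcohols, so only the primary allylic alcohol becomes the enal and the secondary C7 carbinol is kept, without E/Z isomerization under these near-neutral conditions.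

Step 11
Reactants: 18 (2E,6R,8Z,12R)-12-hydroxy-3,9,13-trimethyl-6-{2-[(triethylsilyl)oxy]propan-2-yl}tetradeca-2,8,13-trienal
Product: 19 (1E,2E,6R,8Z,12R)-12-hydroxy-3,9,13-trimethyl-6-{2-[(triethylsilyl)oxy]propan-2-yl}tetradeca-2,8,13-trienal oxime
Conditions: NH2OH·HCl, NaOAc, EtOH, 0 °C to rt
Reagents that add atoms: hydroxylamine hydrochloride, NO.Cl
Why: Condensation of the aldehyde with hydroxylamine (oxime formation) is fast on a β,β-disubstituted enal, where conjugate addition is blocked, and gives the aldoxime that serves as the nitrile oxide precursor.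

Step 12
Reactants: 19 (1E,2E,6R,8Z,12R)-12-hydroxy-3,9,13-trimethyl-6-{2-[(triethylsilyl)oxy]propan-2-yl}tetradeca-2,8,13-trienal oxime
Product: 22 (1R,3Z,7R,8R,11E)-8,10-(epoxynitrilo)-15-[(triethylsilyl)oxy]cembra-3,11-dien-7-ol (isoxazoline O on C8; C=N at C10; C9 the ring CH2), via hydroximoyl chloride 20 (not isolated), via nitrile oxide bromomagnesium alkoxide 21 (not isolated)
Conditions: t-BuOCl (1.0 equiv), CH2Cl2, −78 °C, dark; then syringe-pump addition to i-PrOMgBr (from EtMgBr and i-PrOH, 4 equiv), CH2Cl2, 0 °C to rt, about 1 mM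
Reagents that add atoms: none
Why: t-BuOCl chlorinates the aldoxime carbon to give 20, and i-PrOMgBr then removes HCl and places MgBr on the C7 oxygen, so that the conjugated nitrile oxide and the allylic alkoxide of 21 sit on one magnesium and combine by a concerted [3+2] cycloaddition across C8=C9. The closest known reaction types are the intramolecular nitrile oxide–alkene cycloaddition used as a macrocyclization and the magnesium-alkoxide-directed addition of nitrile oxides to α-branched allylic alcohols, and the two have not yet been used together for a ring of this size, which is where the risk of the route sits. The 14-membered carbocycle closes through C9–C10 in the bridged mode (dipole carbon to the terminal alkene carbon, C8 and C10 becoming bridgeheads), and the isoxazoline closes in the same event through O–C8 as the five-membered ring of the cycloaddition. The new C8 stereocentre should be set by the resident C7 centre, because in the chelated transition state C7–H eclipses C8=C9, the C6 chain points away from the dipole and the magnesium-bound C7 oxygen delivers the dipole oxygen to the face it occupies, which from the 7R alcohol gives 8R. The step needs site selectivity for C8=C9 over C3=C4 and C11=C12, which the rate acceleration by the alkoxide, the lower substitution of the terminal alkene and the medium ring sizes of the alternatives should secure, and it needs regioselectivity, which the polarization of the 1,1-disubstituted alkene and the chelate both direct toward O–C8 and C–C9. Dimerization to the furoxan is held back by slow addition at high dilution.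

Step 13
Reactants: 22 (1R,3Z,7R,8R,11E)-8,10-(epoxynitrilo)-15-[(triethylsilyl)oxy]cembra-3,11-dien-7-ol
Product: 23 (1R,3Z,7R,8R,11E)-8,10-(epoxynitrilo)-15-[(triethylsilyl)oxy]cembra-3,11-dien-7-yl methanesulfonate
Conditions: MsCl, Et3N, CH2Cl2, 0 °C
Reagents that add atoms: methanesulfonyl chloride, CS(=O)(=O)Cl
Why: Mesylation through sulfene (sulfonate ester formation) activates the hindered C7 hydroxyl, the only free hydroxyl, with retention at C7, and the isoxazoline is inert to these conditions.

Step 14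
Reactants: 23 (1R,3Z,7R,8R,11E)-8,10-(epoxynitrilo)-15-[(triethylsilyl)oxy]cembra-3,11-dien-7-yl methanesulfonate
Product: 25 (1R,3Z,7R,8R,11E)-8-hydroxy-10-oxo-15-[(triethylsilyl)oxy]cembra-3,11-dien-7-yl methanesulfonate, via β-hydroxy imine 24 (not isolated)
Conditions: SmI2, THF, 0 °C; O2 quench; then B(OH)3, MeOH/H2O, rt
Reagents that add atoms: water, O
Why: SmI2 cleaves the N–O bond of the conjugated isoxazoline by single-electron reduction to the β-hydroxy imine, which boric acid hydrolyses to the β-hydroxy enone under mildly acidic conditions that should avoid retro-aldol cleavage, alkene reduction and premature displacement of the mesylate.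

Step 15
Reactants: 25 (1R,3Z,7R,8R,11E)-8-hydroxy-10-oxo-15-[(triethylsilyl)oxy]cembra-3,11-dien-7-yl methanesulfonate
Product: 27 (1R,3Z,7R,8R,10S,11E)-8,10-dihydroxy-15-[(triethylsilyl)oxy]cembra-3,11-dien-7-yl methanesulfonate, via diethylboron chelate 26 (not isolated)
Conditions: Et2BOMe, THF/MeOH (4:1), −78 °C; NaBH4, −78 °C; AcOH quench, then repeated evaporation from MeOH
Reagents that add atoms: none
Why: In this Narasaka–Prasad reduction the C8 hydroxyl and the C10 carbonyl are tied into a six-membered diethylboron chelate with the C7 and C11 ring branches equatorial and the C8 methyl axial, and external hydride attacks C10 axially in a 1,2 sense to give the 8,10-syn diol, which is 10S.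

Step 16
Reactants: 27 (1R,3Z,7R,8R,10S,11E)-8,10-dihydroxy-15-[(triethylsilyl)oxy]cembra-3,11-dien-7-yl methanesulfonate
Product: 28 (1R,3Z,7S,8R,10S,11E)-7,8-epoxy-15-[(triethylsilyl)oxy]cembra-3,11-dien-10-ol
Conditions: K2CO3, MeOH, 0 °C to rt
Reagents that add atoms: none
Why: The tertiary C8 alkoxide displaces the adjacent C7 mesylate by intramolecular SN2 reaction (3-exo-tet Williamson closure) with inversion at C7, which turns the 7R,8R hydroxy mesylate into the 7S,8R cis-oxirane, and this closure should outrun attack of the C10 alkoxide on C7.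

Step 17
Reactants: 28 (1R,3Z,7S,8R,10S,11E)-7,8-epoxy-15-[(triethylsilyl)oxy]cembra-3,11-dien-10-ol
Product: 29 (1R,3Z,7S,8R,10S,11E)-7,8-epoxycembra-3,11-diene-10,15-diol
Conditions: Bu4NF, THF, rt
Reagents that add atoms: none
Why: Fluoride cleaves the tertiary triethylsilyl ether (desilylation) without affecting the oxirane, the alkenes or the allylic alcohol.

Step 18
Reactants: 29 (1R,3Z,7S,8R,10S,11E)-7,8-epoxycembra-3,11-diene-10,15-diol
Product: 30 (1R,3Z,7S,8R,10S,11E)-7,8-epoxycembra-3,11-diene-10,15-diyl diacetate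
Conditions: Ac2O, DMAP, Et3N, CH2Cl2, rt to 40 °C
Reagents that add atoms: acetic anhydride, CC(=O)OC(C)=O
Why: Acylation with Ac2O under nucleophilic catalysis by DMAP esterifies the secondary allylic C10 hydroxyl quickly and the tertiary C15 hydroxyl on longer reaction, and the basic medium leaves the trisubstituted oxirane and all four stereocentres untouched.

**Compound list**

1 | (R)-α-terpineol, 2-[(1R)-4-methylcyclohex-3-en-1-yl]propan-2-ol | CC1=CC[C@@H](CC1)C(C)(C)O | starting material
2 | triethyl({2-[(1R)-4-methylcyclohex-3-en-1-yl]propan-2-yl}oxy)silane | CC1=CC[C@@H](CC1)C(C)(C)O[Si](CC)(CC)CC | intermediate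
3 | (3R)-6-oxo-3-{2-[(triethylsilyl)oxy]propan-2-yl}heptanal | CC(=O)CC[C@@H](C(C)(C)O[Si](CC)(CC)CC)CC=O | intermediate
4 | ethyltriphenylphosphonium iodide | CC[P+](c1ccccc1)(c1ccccc1)c1ccccc1.[I-] | starting material
5 | ethylidenetriphenylphosphorane | CC=P(c1ccccc1)(c1ccccc1)c1ccccc1 | intermediate
6 | (1-iodoethyl)triphenylphosphonium iodide | CC(I)[P+](c1ccccc1)(c1ccccc1)c1ccccc1.[I-] | intermediate
7 | (1-iodoethylidene)triphenylphosphorane | CC(I)=P(c1ccccc1)(c1ccccc1)c1ccccc1 | intermediate
8 | (5R,7Z)-8-iodo-5-{2-[(triethylsilyl)oxy]propan-2-yl}non-7-en-2-one | CC(=O)CC[C@@H](C(C)(C)O[Si](CC)(CC)CC)C/C=C(/C)I | intermediate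
9 | tert-butyl 2-(diethoxyphosphoryl)acetate | CCOP(=O)(CC(=O)OC(C)(C)C)OCC | starting material
10 | tert-butyl (2E,6R,8Z)-9-iodo-3-methyl-6-{2-[(triethylsilyl)oxy]propan-2-yl}deca-2,8-dienoate | CC(C)(C)OC(=O)/C=C(\C)CC[C@@H](C(C)(C)O[Si](CC)(CC)CC)C/C=C(/C)I | intermediate
11 | (3-ethoxy-3-oxopropyl)zinc bromide | CCOC(=O)CC[Zn]Br | starting material
12 | 1-tert-butyl 12-ethyl (2E,6R,8Z)-3,9-dimethyl-6-{2-[(triethylsilyl)oxy]propan-2-yl}dodeca-2,8-dienedioate | CC(C)(C)OC(=O)/C=C(\C)CC[C@@H](C(C)(C)O[Si](CC)(CC)CC)C/C=C(/C)CCC(=O)OCC | intermediate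
13 | tert-butyl (2E,6R,8Z)-12-[methoxy(methyl)amino]-3,9-dimethyl-12-oxo-6-{2-[(triethylsilyl)oxy]propan-2-yl}dodeca-2,8-dienoate | CC(C)(C)OC(=O)/C=C(\C)CC[C@@H](C(C)(C)O[Si](CC)(CC)CC)C/C=C(/C)CCC(=O)N(C)OC | intermediate
14 | isopropenylmagnesium bromide | CC(=C)[Mg]Br | starting material
15 | tert-butyl (2E,6R,8Z)-3,9,13-trimethyl-12-oxo-6-{2-[(triethylsilyl)oxy]propan-2-yl}tetradeca-2,8,13-trienoate | CC(C)(C)OC(=O)/C=C(\C)CC[C@@H](C(C)(C)O[Si](CC)(CC)CC)C/C=C(/C)CCC(=O)C(C)=C | intermediate
16 | tert-butyl (2E,6R,8Z,12R)-12-hydroxy-3,9,13-trimethyl-6-{2-[(triethylsilyl)oxy]propan-2-yl}tetradeca-2,8,13-trienoate | CC(C)(C)OC(=O)/C=C(\C)CC[C@@H](C(C)(C)O[Si](CC)(CC)CC)C/C=C(/C)CC[C@@H](O)C(C)=C | intermediate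
17 | (2E,6R,8Z,12R)-3,9,13-trimethyl-6-{2-[(triethylsilyl)oxy]propan-2-yl}tetradeca-2,8,13-triene-1,12-diol | OC/C=C(\C)CC[C@@H](C(C)(C)O[Si](CC)(CC)CC)C/C=C(/C)CC[C@@H](O)C(C)=C | intermediate
18 | (2E,6R,8Z,12R)-12-hydroxy-3,9,13-trimethyl-6-{2-[(triethylsilyl)oxy]propan-2-yl}tetradeca-2,8,13-trienal | O=C/C=C(\C)CC[C@@H](C(C)(C)O[Si](CC)(CC)CC)C/C=C(/C)CC[C@@H](O)C(C)=C | intermediate
19 | (1E,2E,6R,8Z,12R)-12-hydroxy-3,9,13-trimethyl-6-{2-[(triethylsilyl)oxy]propan-2-yl}tetradeca-2,8,13-trienal oxime | O/N=C/C=C(\C)CC[C@@H](C(C)(C)O[Si](CC)(CC)CC)C/C=C(/C)CC[C@@H](O)C(C)=C | intermediate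
20 | (1Z,2E,6R,8Z,12R)-N,12-dihydroxy-3,9,13-trimethyl-6-{2-[(triethylsilyl)oxy]propan-2-yl}tetradeca-2,8,13-trienimidoyl chloride | O/N=C(\Cl)/C=C(\C)CC[C@@H](C(C)(C)O[Si](CC)(CC)CC)C/C=C(/C)CC[C@@H](O)C(C)=C | intermediate
21 | (2E,6R,8Z,12R)-12-[(bromomagnesio)oxy]-3,9,13-trimethyl-6-{2-[(triethylsilyl)oxy]propan-2-yl}tetradeca-2,8,13-trienenitrile oxide | [O-][N+]#C/C=C(\C)CC[C@@H](C(C)(C)O[Si](CC)(CC)CC)C/C=C(/C)CC[C@@H](O[Mg]Br)C(C)=C | intermediate
22 | (1R,3Z,7R,8R,11E)-8,10-(epoxynitrilo)-15-[(triethylsilyl)oxy]cembra-3,11-dien-7-ol | C[C@]12CC(=NO1)/C=C(\C)CC[C@@H](C(C)(C)O[Si](CC)(CC)CC)C/C=C(/C)CC[C@H]2O | intermediate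
23 | (1R,3Z,7R,8R,11E)-8,10-(epoxynitrilo)-15-[(triethylsilyl)oxy]cembra-3,11-dien-7-yl methanesulfonate | C[C@]12CC(=NO1)/C=C(\C)CC[C@@H](C(C)(C)O[Si](CC)(CC)CC)C/C=C(/C)CC[C@H]2OS(C)(=O)=O | intermediate
24 | (1R,3Z,7R,8R,11E)-8-hydroxy-10-imino-15-[(triethylsilyl)oxy]cembra-3,11-dien-7-yl methanesulfonate | N=C1/C=C(\C)CC[C@@H](C(C)(C)O[Si](CC)(CC)CC)C/C=C(/C)CC[C@@H](OS(C)(=O)=O)[C@](C)(O)C1 | intermediate
25 | (1R,3Z,7R,8R,11E)-8-hydroxy-10-oxo-15-[(triethylsilyl)oxy]cembra-3,11-dien-7-yl methanesulfonate | O=C1/C=C(\C)CC[C@@H](C(C)(C)O[Si](CC)(CC)CC)C/C=C(/C)CC[C@@H](OS(C)(=O)=O)[C@](C)(O)C1 | intermediate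
26 | (1R,3Z,7R,8R,11E)-8-[(diethylboranyl)oxy]-10-oxo-15-[(triethylsilyl)oxy]cembra-3,11-dien-7-yl methanesulfonate | O=C1/C=C(\C)CC[C@@H](C(C)(C)O[Si](CC)(CC)CC)C/C=C(/C)CC[C@@H](OS(C)(=O)=O)[C@](C)(OB(CC)CC)C1 | intermediate
27 | (1R,3Z,7R,8R,10S,11E)-8,10-dihydroxy-15-[(triethylsilyl)oxy]cembra-3,11-dien-7-yl methanesulfonate | O[C@@H]1/C=C(\C)CC[C@@H](C(C)(C)O[Si](CC)(CC)CC)C/C=C(/C)CC[C@@H](OS(C)(=O)=O)[C@](C)(O)C1 | intermediate
28 | (1R,3Z,7S,8R,10S,11E)-7,8-epoxy-15-[(triethylsilyl)oxy]cembra-3,11-dien-10-ol | O[C@@H]1/C=C(\C)CC[C@@H](C(C)(C)O[Si](CC)(CC)CC)C/C=C(/C)CC[C@@H]2O[C@]2(C)C1 | intermediate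
29 | (1R,3Z,7S,8R,10S,11E)-7,8-epoxycembra-3,11-diene-10,15-diol | O[C@@H]1/C=C(\C)CC[C@@H](C(C)(C)O)C/C=C(/C)CC[C@@H]2O[C@]2(C)C1 | intermediate
30 | (1R,3Z,7S,8R,10S,11E)-7,8-epoxycembra-3,11-diene-10,15-diyl diacetate (CNP0282098.1) | CC(=O)O[C@@H]1/C=C(\C)CC[C@@H](C(C)(C)OC(C)=O)C/C=C(/C)CC[C@@H]2O[C@]2(C)C1 | target

**Step count**

Total step count: 18. Longest linear sequence: 18 steps, from 1 to 30.

**Steps most likely to fail**

Step 12. The nitrile oxide may be consumed by intermolecular pathways (furoxan formation, oligomers) faster than the chelated ten-atom chain folds. Alternatively the strain of the closing macrocycle may override the chelate, so that both faces of C8=C9 are attacked and the C8 configuration is eroded. The fallback makes the C9–C10 and O–C8 bonds intermolecularly, where direction by the magnesium alkoxide is established chemistry, and closes the ring afterwards at C11=C12 by metathesis. It sets out from 8. Wittig methylenation of the methyl ketone (Ph3PCH3Br, NaN(SiMe3)2, THF) gives the diene iodide triethyl({2-[(5R,7Z)-8-iodo-2-methylnona-1,7-dien-5-yl]propan-2-yl}oxy)silane F1. Negishi coupling with 11 as in step 5 gives the ethyl ester F2, amidation as in step 6 gives the Weinreb amide F3, and addition of 14 as in step 7 gives the isopropenyl ketone F4. CBS reduction as in step 8 gives the allylic alcohol F5. The bromomagnesium alkoxide of F5 is combined with the nitrile oxide generated from (E)-but-2-enal oxime (t-BuOCl, then i-PrOMgBr, CH2Cl2) to give the 3-propenylisoxazoline carbinol F6. The sense of induction at C8 should be the same as in step 12, and the remote 1,1-disubstituted alkene, which carries no alkoxide, should be left alone. Ring-closing metathesis of F6 (second-generation Grubbs catalyst, CH2Cl2, reflux, high dilution) between the propenyl group and the C12 methylidene expels propene and comes back to the route at 22. The price is that the C11=C12 geometry is then set by the metathesis, where the conjugated E isomer is expected to be favoured but is not assured.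

Step 15. Hydride may fail to reach C10 along the axial trajectory of the boron chelate, because the axial C8 methyl and the transannular chain shield that face, so that the 10R epimer forms in part or mainly. The fallback no longer sets C10 in the reduction but by a later inversion. It sets out from 25. Evans–Saksena reduction with Me4NBH(OAc)3 (MeCN/AcOH, −20 °C), which delivers hydride internally from the C8-bound borohydride, is used on purpose to make the 8,10-anti diol, the 10R epimer of 27, F7. K2CO3 in MeOH closes the oxirane as in step 16 to give the 10R epoxy alcohol F8. Mitsunobu reaction with acetic acid (PPh3, diisopropyl azodicarboxylate, toluene, 0 °C) displaces the activated C10 oxygen with inversion and gives the 10S acetate F9. Desilylation with Bu4NF buffered with AcOH gives the C15 alcohol F10. Acetylation of the tertiary hydroxyl (Ac2O, DMAP, Et3N) comes back to the route at 30.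

Step 16. The secondary C10 alkoxide may attack C7 in a 5-exo-tet displacement and form a tetrahydrofuran bridging C7 and C10, in competition with the 3-exo-tet closure from the C8 alkoxide. The fallback caps the competing nucleophile before base is applied. It sets out from 27. Et3SiCl and imidazole (DMF, 0 °C) silylate only the secondary C10 hydroxyl and give the bis-silyl hydroxy mesylate F11. K2CO3 in MeOH then has only the C8 alkoxide to work with and gives the bis-silyl epoxide F12. Bu4NF removes both triethylsilyl groups in one operation and comes back to the route at 29.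

**Further compounds**

F1 | step 12 | triethyl({2-[(5R,7Z)-8-iodo-2-methylnona-1,7-dien-5-yl]propan-2-yl}oxy)silane | C=C(C)CC[C@@H](C(C)(C)O[Si](CC)(CC)CC)C/C=C(/C)I
F2 | step 12 | ethyl (4Z,7R)-4,10-dimethyl-7-{2-[(triethylsilyl)oxy]propan-2-yl}undeca-4,10-dienoate | C=C(C)CC[C@@H](C(C)(C)O[Si](CC)(CC)CC)C/C=C(/C)CCC(=O)OCC
F3 | step 12 | (4Z,7R)-N-methoxy-N,4,10-trimethyl-7-{2-[(triethylsilyl)oxy]propan-2-yl}undeca-4,10-dienamide | C=C(C)CC[C@@H](C(C)(C)O[Si](CC)(CC)CC)C/C=C(/C)CCC(=O)N(C)OC
F4 | step 12 | (6Z,9R)-2,6,12-trimethyl-9-{2-[(triethylsilyl)oxy]propan-2-yl}trideca-1,6,12-trien-3-one | C=C(C)CC[C@@H](C(C)(C)O[Si](CC)(CC)CC)C/C=C(/C)CCC(=O)C(C)=C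
F5 | step 12 | (3R,6Z,9R)-2,6,12-trimethyl-9-{2-[(triethylsilyl)oxy]propan-2-yl}trideca-1,6,12-trien-3-ol | C=C(C)CC[C@@H](C(C)(C)O[Si](CC)(CC)CC)C/C=C(/C)CC[C@@H](O)C(C)=C
F6 | step 12 | (1R,4Z,7R)-4,10-dimethyl-1-{(5R)-5-methyl-3-[(1E)-prop-1-en-1-yl]-4,5-dihydro-1,2-oxazol-5-yl}-7-{2-[(triethylsilyl)oxy]propan-2-yl}undeca-4,10-dien-1-ol | C[C@@]1(CC(=NO1)/C=C/C)[C@H](O)CC/C(C)=C\C[C@@H](CCC(C)=C)C(C)(C)O[Si](CC)(CC)CC
F7 | step 15 | (1R,3Z,7R,8R,10R,11E)-8,10-dihydroxy-15-[(triethylsilyl)oxy]cembra-3,11-dien-7-yl methanesulfonate | O[C@H]1/C=C(\C)CC[C@@H](C(C)(C)O[Si](CC)(CC)CC)C/C=C(/C)CC[C@@H](OS(C)(=O)=O)[C@](C)(O)C1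
F8 | step 15 | (1R,3Z,7S,8R,10R,11E)-7,8-epoxy-15-[(triethylsilyl)oxy]cembra-3,11-dien-10-ol | O[C@H]1/C=C(\C)CC[C@@H](C(C)(C)O[Si](CC)(CC)CC)C/C=C(/C)CC[C@@H]2O[C@]2(C)C1
F9 | step 15 | (1R,3Z,7S,8R,10S,11E)-7,8-epoxy-15-[(triethylsilyl)oxy]cembra-3,11-dien-10-yl acetate | CC(=O)O[C@@H]1/C=C(\C)CC[C@@H](C(C)(C)O[Si](CC)(CC)CC)C/C=C(/C)CC[C@@H]2O[C@]2(C)C1
F10 | step 15 | (1R,3Z,7S,8R,10S,11E)-7,8-epoxy-15-hydroxycembra-3,11-dien-10-yl acetate | CC(=O)O[C@@H]1/C=C(\C)CC[C@@H](C(C)(C)O)C/C=C(/C)CC[C@@H]2O[C@]2(C)C1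
F11 | step 16 | (1R,3Z,7R,8R,10S,11E)-8-hydroxy-10,15-bis[(triethylsilyl)oxy]cembra-3,11-dien-7-yl methanesulfonate | CC[Si](CC)(CC)O[C@@H]1/C=C(\C)CC[C@@H](C(C)(C)O[Si](CC)(CC)CC)C/C=C(/C)CC[C@@H](OS(C)(=O)=O)[C@](C)(O)C1
F12 | step 16 | (1R,3Z,7S,8R,10S,11E)-7,8-epoxy-10,15-bis[(triethylsilyl)oxy]cembra-3,11-diene | CC[Si](CC)(CC)O[C@@H]1/C=C(\C)CC[C@@H](C(C)(C)O[Si](CC)(CC)CC)C/C=C(/C)CC[C@@H]2O[C@]2(C)C1
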